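**Your target.** I assume each target costs one reagent, as does each uncatalysed product and each second substrate used. You suspect this flask is the blue run, only slower, but the reagent balance shows a sharper difference. In this flask the cover is 70.0%: the reagent charged as a fraction of both substrates charged. The blue run had 107%. So reagent is the limiting reagent in this flask, but not in the blue run. On that assumption, the fraction of reagent used, times the cover, gives the fraction of the joint substrate charge turned to products.

- blue: starting material 0.20 M; second substrate 0.10 M (fed, over 50 min); reagent 0.32 M; free catalyst 20 mM; run made earlier
- flask: starting material 0.20 M; second substrate 0.100 M (fed, over 50 min); reagent 0.210 M; free catalyst 20 mM; time 8.0 h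

blue run (percent of the starting material charged)

| time / h | starting material / % | target / % |
|---|---|---|
| 0.200 | 87.8 | 9.7 |
| 0.667 | 70.3 | 20.8 |
| 1.00 | 64.4 | 24.7 |
| 1.50 | 56.8 | 28.4 |
| 2.50 | 46.9 | 32.7 |

(standard deviation of a reading: 0.5 percentage points)

- the earlier runs were read with a standard deviation of 0.5 percentage points
- the reaction counts as stopped when no species that holds the starting material changes by six tenths of a point or more over the second half of the time

1. which holds at 8.0 h: what has brought the reaction to rest, or that it has not come to rest (no working catalyst is left / it is still moving / all of the starting material has reacted / the reagent has run out first / forward and back rates have come level)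
2. part of the starting material gone at 8.0 h
3. the target standing at 8.0 h, as a percentage of the starting material charged
4. the uncatalysed product standing at 8.0 h, as a percentage of the starting material charged

**My reckoning.** Both routes from the starting material take reagent, so I scale the blue run by the ratio of reagent charges, 65.6%. The blue run had lost 53.1% of its starting material by 2.50 h, so this flask should have lost about 34.8% by then. I take that as my low mark for 8.0 h. The cover is my high mark, reached if both substrates go in step and the reagent is used up. I commit to the middle, 52.4% gone. The blue reading at 2.50 h puts 61.6% of the loss in target. That gives 32.3% target, and I book the remaining 20.1% as uncatalysed product. If the second substrate goes at the same fraction, I reckon 25.1% of the reagent left, since my conversion is less than the cover, so I call the flask still moving.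

**The forecast.** It says it is still moving, with 65% gone, 39% target and 26% uncatalysed product, higher than my conversion, and concludes: “The reaction is therefore still moving.”

**The flask.** It gives it is still moving, with 51.7% gone, 26.0% target and 19.7% uncatalysed product.

    starting material + free catalyst ⇌ catalyst intermediate A (K = 1.70 L mol⁻¹, k = 0.0320 L mol⁻¹ s⁻¹)
    reagent + catalyst intermediate A → free catalyst + target (k = 0.0250 L mol⁻¹ s⁻¹)
    second substrate + free catalyst ⇌ catalyst intermediate B (K = 850 L mol⁻¹, k = 0.0110 L mol⁻¹ s⁻¹)
    reagent + catalyst intermediate B → free catalyst + second product (k = 0.00470 L mol⁻¹ s⁻¹)
    free catalyst + target → free catalyst + over-reaction product (k = 0.00360 L mol⁻¹ s⁻¹)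
    starting material + reagent → uncatalysed product (k = 1.10 × 10⁻⁴ L mol⁻¹ s⁻¹)
    free catalyst → spent catalyst (k = 1.90 × 10⁻⁴ s⁻¹)

**What ran.** At the end of the feed, 0.833 h, the flask held 31.5% of its catalyst free and 30.9% as spent catalyst. From 4.00 h to 8.00 h spent catalyst rose to 86.7% and target went from 25.1% to 26.0%, while uncatalysed product climbed from 14.3% to 19.7% with 26% of the reagent left. The reagent used, times the cover, gives 51.8% of the joint substrate charge turned to products, and the unbound substrates show 52.4% gone. The neighbour with 0.84 M of reagent has a cover of 280%, and at 8.00 h it keeps 70% of its reagent with 97.2% of its starting material gone.

All runs were computed for an exercise; noise was put on by code.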